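**Assumption:** the target is taken exactly as drawn, i.e. the trans-(1R,2S) 1-aryl-1,2-dihydronaphthalene-2,3-dicarboxylate core (C1 = aryl-bearing carbon, C2 = adjacent sp3 carbon) esterified twice with (R)-3-(3,4-dihydroxyphenyl)lactic acid.

**Retrosynthetic overview** (Ar = 2,2-dimethyl-1,3-benzodioxol-5-yl)
1. All four arene rings come from catechol (1) via acetonide 2 and iodide 3; both side-chain stereocentres come from methyl (R)-glycidate (4); acryloyl chloride (5) supplies both C3 acyl units.
2. 3 + 4 + 5 give acrylate 6; Heck coupling with 3 gives protected methyl rosmarinate 7; bromination/elimination of part of 7 gives α-bromide 8.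
3. Key disconnection: C2–C3 and C1–C8a of dihydronaphthalene 9 form in one photoredox radical cascade. The vinyl radical from 8 adds to the alkene of 7, and the resulting benzylic radical closes onto the aryl ring of the radical partner. This is a cross-annulation of two different partners, not a phenol oxidative dimerisation.
4. Ring order: the benzene rings are carried through from 1; the central ring of the dihydronaphthalene is the only ring formed, in the cascade. 9 → 10 → 11 is deprotection only.

**Route**

Step 1
Reactants: 1, catechol
Product: 2, 2,2-dimethyl-1,3-benzodioxole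
Conditions: 2,2-dimethoxypropane, TsOH·H2O (cat.), PhMe, reflux, MeOH removed (4 Å MS Soxhlet)
Reagents that add atoms: 2,2-dimethoxypropane, COC(C)(C)OC
Why: Acid-catalysed transketalisation driven by methanol removal masks the catechol, which would otherwise quench the Grignard and radical steps, as an acid-labile acetonide.

Step 2
Reactants: 2, 2,2-dimethyl-1,3-benzodioxole
Product: 3, 5-iodo-2,2-dimethyl-1,3-benzodioxole
Conditions: NIS, TFA (cat.), MeCN, rt, dark
Reagents that add atoms: N-iodosuccinimide, O=C1CCC(=O)N1I
Why: Electrophilic aromatic iodination of the benzodioxole occurs para to a ring oxygen (C5), the only electronically favoured open position.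

Step 3
Reactants: 3, 5-iodo-2,2-dimethyl-1,3-benzodioxole; 4, methyl (R)-glycidate; 5, acryloyl chloride
Product: 6, methyl (2R)-2-(acryloyloxy)-3-Ar-propanoate
Conditions: Mg, THF, 40 °C; add to CuI (10 mol %) + 4 (1.1 equiv), THF, –40 → –20 °C; then 5 (1.5 equiv), –20 → 0 °C
Reagents that add atoms: none (all new atoms come from 3, 4 and 5)
Why: Copper-catalysed Grignard opening of the epoxide at its unsubstituted CH2 (SN2) leaves the C2 stereocentre untouched (R retained), and the magnesium alkoxide is O-acylated in the same pot.

Step 4
Reactants: 6, methyl (2R)-2-(acryloyloxy)-3-Ar-propanoate; 3, 5-iodo-2,2-dimethyl-1,3-benzodioxole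
Product: 7, methyl (2R)-2-{[(E)-3-Ar-prop-2-enoyl]oxy}-3-Ar-propanoate (bis-acetonide of methyl rosmarinate)
Conditions: Pd(OAc)2 (5 mol %), n-Bu4NCl, NaHCO3, DMF, 70 °C
Reagents that add atoms: none
Why: Mizoroki–Heck coupling (Jeffery conditions) of the aryl iodide with the acrylate gives the E-cinnamate under base mild enough not to epimerise the α-acyloxy ester.

Step 5
Reactants: 7, protected methyl rosmarinate (about 30% of the batch)
Product: 8, methyl (2R)-2-{[(Z)-2-bromo-3-Ar-prop-2-enoyl]oxy}-3-Ar-propanoate
Conditions: Br2 (1.0 equiv), CH2Cl2, –78 °C; then Et3N, –78 °C → rt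
Reagents that add atoms: bromine, BrBr
Why: Anti addition of Br2 to the electron-rich cinnamate C=C, which is faster at –78 °C than ring bromination, followed by dehydrobromination through the acidic α-H, gives the (Z)-α-bromocinnamate; the alkene geometry is lost anyway in the next step.

Step 6
Reactants: 8, α-bromide (1 equiv); 7, protected methyl rosmarinate (2.5 equiv, excess recovered)
Product: 9, bis[(2R)-1-methoxy-1-oxo-3-Ar-propan-2-yl] (1R,2S)-1-Ar-6,7-(isopropylidenedioxy)-1,2-dihydronaphthalene-2,3-dicarboxylate, separated by chromatography from its (1S,2R) core diastereomer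
Conditions: fac-Ir(ppy)3 (2 mol %), 2,6-lutidine, DMF, 455 nm LEDs, rt, degassed
Reagents that add atoms: none
Why: Proposed new method: excited Ir(III) reduces the C–Br bond of 8 to an α-alkoxycarbonyl vinyl radical (C3), which adds to the ester-bearing carbon of 7 (C2–C3 bond) to give the p-alkoxybenzyl radical at C1; this closes onto the ortho carbon para to oxygen of the radical partner's aryl ring (C1–C8a), either directly or after oxidation to the cation, and Ir(IV) oxidation/deprotonation rearomatises. Ring closure with the C1 aryl and C2 ester anti should give the 1,2-trans product, but the absolute sense is biased only by the two (R)-ester groups and is expected to be modest, so the (1R,2S) diastereomer is isolated here. The closest known reaction type is the visible-light photoredox addition–cyclisation of vinyl radicals from α-bromochalcones/α-bromocinnamates with alkenes or heteroarenes to give 1,2-dihydronaphthalenes.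

Step 7
Reactants: 9, tetra-acetonide dimethyl ester
Product: 10, (1R,2S)-tetra-acetonide of rabdosiin (both side-chain CO2H free)
Conditions: Me3SnOH (10 equiv), ClCH2CH2Cl, 70 °C; aq. KHSO4 work-up
Reagents that add atoms: trimethyltin hydroxide, C[Sn](C)(C)O (its oxygen becomes the OH of each new CO2H)
Why: Trimethyltin hydroxide ester hydrolysis should cleave the two unhindered, α-acyloxy-activated methyl esters in preference to the two hindered secondary-alkyl esters of the core, without epimerising C2 or the side-chain centres.

Step 8
Reactants: 10, tetra-acetonide diacid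
Product: 11, rabdosiin
Conditions: TFA/H2O (9:1), 0 °C → rt, Ar; reverse-phase HPLC
Reagents that add atoms: none (water only hydrolyses the ketals; its oxygen leaves in acetone)
Why: Acid-catalysed ketal hydrolysis frees the four catechols, while the ester links, the conjugated C3=C4 alkene and all four stereocentres are stable to TFA.

**Compound list**
1 | catechol | Oc1ccccc1O | starting material
2 | 2,2-dimethyl-1,3-benzodioxole | CC1(C)Oc2ccccc2O1 | intermediate
3 | 5-iodo-2,2-dimethyl-1,3-benzodioxole | CC1(C)Oc2ccc(I)cc2O1 | intermediate
4 | methyl (R)-oxirane-2-carboxylate (methyl (R)-glycidate) | COC(=O)[C@H]1CO1 | starting material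
5 | acryloyl chloride | C=CC(=O)Cl | starting material
6 | methyl (2R)-2-(acryloyloxy)-3-(2,2-dimethyl-1,3-benzodioxol-5-yl)propanoate | C=CC(=O)O[C@H](Cc1ccc2OC(C)(C)Oc2c1)C(=O)OC | intermediate
7 | methyl (2R)-2-{[(E)-3-Ar-acryloyl]oxy}-3-Ar-propanoate | O=C(/C=C/c1ccc2OC(C)(C)Oc2c1)O[C@H](Cc1ccc2OC(C)(C)Oc2c1)C(=O)OC | intermediate
8 | methyl (2R)-2-{[(Z)-2-bromo-3-Ar-acryloyl]oxy}-3-Ar-propanoate | O=C(/C(Br)=C/c1ccc2OC(C)(C)Oc2c1)O[C@H](Cc1ccc2OC(C)(C)Oc2c1)C(=O)OC | intermediate
9 | (1R,2S)-rabdosiin tetra-acetonide dimethyl ester | O=C(O[C@H](Cc1ccc2OC(C)(C)Oc2c1)C(=O)OC)C1=Cc2cc3OC(C)(C)Oc3cc2[C@@H](c2ccc3OC(C)(C)Oc3c2)[C@@H]1C(=O)O[C@H](Cc1ccc2OC(C)(C)Oc2c1)C(=O)OC | intermediate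
10 | (1R,2S)-rabdosiin tetra-acetonide | O=C(O[C@H](Cc1ccc2OC(C)(C)Oc2c1)C(=O)O)C1=Cc2cc3OC(C)(C)Oc3cc2[C@@H](c2ccc3OC(C)(C)Oc3c2)[C@@H]1C(=O)O[C@H](Cc1ccc2OC(C)(C)Oc2c1)C(=O)O | intermediate
11 | rabdosiin | O=C(O[C@H](Cc1ccc(O)c(O)c1)C(=O)O)C1=Cc2cc(O)c(O)cc2[C@@H](c2ccc(O)c(O)c2)[C@@H]1C(=O)O[C@H](Cc1ccc(O)c(O)c1)C(=O)O | target

**Total steps:** 8. **Longest linear sequence:** 8 (1 → 2 → 3 → 6 → 7 → 8 → 9 → 10 → 11; 3 and 7 are each used twice).

**Steps most likely to fail**
1. Step 6. The vinyl radical may add slowly to a β-substituted acrylate, 8 may simply be reduced back to 7, the ring may close at the wrong ortho position, and facial control from the remote (R)-esters may be poor. Fallback: reductively homocouple 8 with Ni(0) to the C2-symmetric (E,E)-2,3-bis(arylmethylene)succinate bis-ester, then close the ring by acridinium-photoredox radical-cation hydroarylation (C1–C8a formed on the styrene radical cation, H returned to C2 by a thiol HAT co-catalyst), and separate the diastereomers as before.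
2. Step 5. Ring bromination of the electron-rich side-chain arene or decomposition of the benzylic dibromide may compete. Fallback: change the assembly order. Run the Heck reaction of 3 with acrylic acid, do the Br2/Et3N sequence on the cinnamic acid (no side-chain arene present), then esterify (DCC/DMAP) with the hydroxy ester obtained by quenching step 3 with NH4Cl instead of 5.
3. Step 7. Cleavage of the two methyl esters may be incomplete or may touch the core esters. Fallback: change the carboxyl strategy from the start. Open potassium (R)-glycidate with the same aryl copper/Grignard reagent and carry the two side-chain acids unprotected (as lutidinium carboxylates in the photoredox step), so the end game is the TFA step alone.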